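All runs were generated by integration for substances that don't exist.

The leftover in the zeta run was what I read first: the starting material still unreacted stood beside a nearly equal amount of target.

the same everywhere: temperature 25 °C
- zeta: starting material 1 M (fed, over 2.5 h); protic impurity 0.60 M; run made earlier; the fed solution adds 0.50 times the starting volume
- south-west: starting material 1.0 M; protic impurity 0.300 M; everything together at the start, the whole solution of starting material included, so that from the start the volume is larger by 0.50 times the starting volume; time 2.5 h
- north-east: starting material 1.0 M (fed, over 2.5 h); protic impurity 0.300 M; the fed solution adds 0.50 times the starting volume; time 2.5 h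

zeta run (percent of the starting material charged)

| time / min | target / % | starting material / % |
|---|---|---|
| 2.50 | 0.5 | 1.0 |
| 4.00 | 0.7 | 1.1 |
| 6.00 | 1.2 | 1.7 |
| 10.0 | 1.6 | 2.8 |
| 20.0 | 3.1 | 3.9 |
| 30.0 | 5.5 | 5.7 |

(each reading ± 0.5 percentage points)

- amounts are per litre of the starting volume; all of the dose is in the solution fed
- a reading or a percentage of target counts all its forms, free or not
- percentages count the whole charge, also what has not yet gone in
- no earlier run changes the charge of protic impurity; that part of a forecast is a guess

* the winner by amount of target, in percent of the starting material charged; "neither" if no more than 2 percentage points parts them (south-west / north-east / neither)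
* how much target is there at the end, in percent of the starting material charged: south-west
* how much target is there at the end, in percent of the starting material charged: north-east

I ordered the time scales from the fastest up. On the lowest rung I put the exchange of starting material with target, though the first reading, 0.5% of target beside 1.0% of starting material at 2.50 min, lay too near the scatter of 0.5 percentage points to show whether that exchange had finished by then. At 30.0 min the two stood level within the scatter, at 5.5% and 5.7%. So I assumed that the pair came close to a pre-equilibrium later in the feed and defined the partition ratio, c(target)/c(starting material), the proportion in which the pair shares what is in solution. From the last two readings, which stand furthest above the scatter, I read 0.896.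

On the next rung stood the lifetime of the pair. By 30.0 min the zeta feed had delivered 20.0%, the pair held 11.2%, and so 8.80% had gone elsewhere. Taking the mean stock as half the final one gave a lifetime of 19.1 min, shorter than the dosing time of 2.5 h.

The top rung was the feed. I expected the north-east flask to hold a standing stock of 12.7%, which is 6.01% of target. The south-west flask had 7.85 lifetimes without supply, which left 0.0183% of target. No run varied the protic impurity, so carrying this lifetime over was a guess. I therefore favoured north-east, with little target in either flask.

The forecast differed: south-west as winner, with 75% (68% to 82%) for south-west and 64% (55% to 72%) for north-east. Its words were: “South-west should win, though the first-order assumption and stoichiometric impurity use are extrapolated”.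

The flasks gave 14.4% of target in north-east and 7.08% in south-west, both above my reckoning, and north-east won.

    starting material + protic impurity → quenched substrate (k = 0.00150 M⁻¹ s⁻¹, Ea = 50.0 kJ mol⁻¹)
    starting material ⇌ isomer of the product (K = 2.60, k = 4.40 × 10⁻⁴ s⁻¹, Ea = 95.0 kJ mol⁻¹, ΔH = 23.0 kJ mol⁻¹)
    starting material ⇌ target (K = 0.890, k = 0.00510 s⁻¹, Ea = 93.0 kJ mol⁻¹, ΔH = −26.0 kJ mol⁻¹)
    starting material ⇌ dormant form (K = 0.310, k = 4.40 × 10⁻⁴ s⁻¹, Ea = 91.0 kJ mol⁻¹, ΔH = −14.0 kJ mol⁻¹)
    starting material ⇌ third isomer (K = 45.0, k = 2.30 × 10⁻⁴ s⁻¹, Ea = 95.0 kJ mol⁻¹, ΔH = −90.0 kJ mol⁻¹)
    crystals ⇌ target, rate k6*(cs6 - [target]) while solid is left; crystals form when [target] > cs6 (solubility = 0.550 M, k = 0.0580 s⁻¹)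
    (constants at 25 °C)

In north-east the exchange has a relaxation half-life of 1.07 min, short against 2.5 h. The partition ratio times the 16.4% of starting material left in north-east gives 14.7% of target, and the flask held 14.4%. The north-east flask left until 6.0 h kept 5.53% of starting material, which the ratio turns into 4.95%, and it held 4.95%.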